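**Retrosynthetic overview**
- The depside C(=O)–O bond between the ring B acyl group (4-hydroxy-2-methoxy-6-propylbenzoyl) and O3 of ring A (the acetophenone ring) is cut first. Both halves carry benzyl ethers that are removed in the last step.
- Feature used: in ring A the acetyl-bearing C1 and the pentyl-bearing C6 are neighbours, with C1 beside oxygenated C2 and C6 beside the only ring CH (C5). This is the pattern left when a 3-alkoxybenzyne takes a carbon nucleophile at its distal carbon and a carbon electrophile at its proximal carbon.
- C6–pentyl and C1–acetyl are therefore cut together, back to 3,4,5-trimethoxybenzyne, pentylmagnesium bromide and N-methoxy-N-methylacetamide. The aryne comes from the ortho-iodo triflate of symmetric 3,4,5-trimethoxyphenol.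
- The three ring A oxygens are told apart afterwards: BBr3, then O4-selective benzylation, then O3-selective acylation, while O2 stays chelated to the ketone. The ring B acid comes from 5-propylresorcinol by formylation, O4-benzylation, O2-methylation and oxidation.
- No ring is formed; both benzene rings are bought.

Key step: step 3

Remark on the chemistry: the target has no stereocentre, so no SMILES carries a stereodescriptor; pentylmagnesium bromide (Et2O solution) and 5-propylresorcinol are taken as commercial.

**Step 1**
Reactants: 1 3,4,5-trimethoxyphenol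
Product: 2 2-iodo-3,4,5-trimethoxyphenol
Conditions: NIS (1.0 equiv, added slowly), MeCN, −20 → 0 °C, dark
Reagents that add atoms: N-iodosuccinimide, O=C1CCC(=O)N1I
Why: Electrophilic aromatic iodination; the two free ring positions are equivalent, each being ortho to the hydroxyl and ortho/para to methoxy groups, so one equivalent of a mild iodonium source in the cold should stop at the mono-iodide without oxidising the phenol.

**Step 2**
Reactants: 2 2-iodo-3,4,5-trimethoxyphenol
Product: 3 2-iodo-3,4,5-trimethoxyphenyl trifluoromethanesulfonate
Conditions: Tf2O (1.2 equiv), pyridine (2 equiv), CH2Cl2, 0 °C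
Reagents that add atoms: trifluoromethanesulfonic anhydride, O=S(=O)(OS(=O)(=O)C(F)(F)F)C(F)(F)F
Why: O-sulfonylation of a phenol (aryl triflate formation), to which the aryl iodide and the methyl ethers are inert.

**Step 3**
Reactants: 3 2-iodo-3,4,5-trimethoxyphenyl trifluoromethanesulfonate; 4 pentylmagnesium bromide; 5 N-methoxy-N-methylacetamide
Product: 10 1-(2,3,4-trimethoxy-6-pentylphenyl)ethan-1-one, via magnesiated triflate 6 (not isolated), via 3,4,5-trimethoxybenzyne 7 (not isolated), via arylmagnesium bromide 8 (not isolated), via chelated tetrahedral adduct 9 (not isolated)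
Conditions: 4 (3.5 equiv) in THF/Et2O, −78 °C, slow addition of 3; −78 → 0 °C; then 5 (5 equiv), 0 °C → rt; 1 M HCl
Reagents that add atoms: pentylmagnesium bromide 4, CCCCC[Mg]Br; N-methoxy-N-methylacetamide 5, CC(=O)N(C)OC
Why: Iodine–magnesium exchange between 3 and a first equivalent of 4 gives the ortho-magnesiated triflate 6, which expels Mg(OTf)Br already in the cold and releases aryne 7, whose strained triple bond has a methoxy-bearing carbon on one side and a CH on the other. A second equivalent of 4 carbomagnesiates 7, placing pentyl on the aryne carbon remote from the methoxy group (the more electrophilic terminus of the distorted aryne) and magnesium on the carbon beside it, where the inductively withdrawing, magnesium-binding oxygen stabilises the developing carbanion. Regioselectivity is thus the only selectivity needed, and the flanking methoxy group secures it. Arylmagnesium 8 then adds to the Weinreb amide 5, and the magnesium chelate 9 survives until the acid quench, so no second addition to the ketone can occur. The closest known chemistry is the addition of Grignard reagents to arynes released from 2-iodoaryl sulfonates or triflates by halogen–magnesium exchange with electrophilic trapping of the new arylmagnesium, joined here to the Weinreb ketone synthesis; no ring is closed and no stereocentre persists, because the racemic carbinolamine carbon of 9 is lost on work-up. Slow inverse addition of 3 into excess 4 keeps 8 from exchanging with unreacted 3 or adding to 7, and the excess of 5 absorbs leftover 4, which gives only easily removed heptan-2-one.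

**Step 4**
Reactants: 10 1-(2,3,4-trimethoxy-6-pentylphenyl)ethan-1-one
Product: 11 1-(2,3,4-trihydroxy-6-pentylphenyl)ethan-1-one
Conditions: BBr3 (5 equiv), CH2Cl2, −78 °C → rt; then ice-water
Reagents that add atoms: none
Why: Lewis-acid cleavage of aryl methyl ethers with BBr3, in which the ketone is only complexed reversibly and hydrolysis of the aryl borates should free all three phenols.

**Step 5**
Reactants: 11 1-(2,3,4-trihydroxy-6-pentylphenyl)ethan-1-one
Product: 12 1-[4-(benzyloxy)-2,3-dihydroxy-6-pentylphenyl]ethan-1-one
Conditions: BnBr (1.05 equiv), KHCO3 (1.2 equiv), DMF, 40 °C, argon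
Reagents that add atoms: benzyl bromide, BrCc1ccccc1
Why: Williamson etherification under weak-base control; the 4-OH para to the acetyl group is the most acidic and least hindered phenol, the 2-OH is tied up in a hydrogen bond to the ketone and the 3-OH is flanked on both sides, so hydrogencarbonate and one equivalent of halide should alkylate O4 only, as is known for 2,3,4-trihydroxyaryl carbonyl compounds.

**Step 6**
Reactants: 13 5-propylbenzene-1,3-diol (5-propylresorcinol)
Product: 15 2,4-dihydroxy-6-propylbenzaldehyde, via aryl iminium chloride 14 (not isolated)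
Conditions: POCl3 (1.5 equiv), DMF, 0 °C → rt; then ice-water
Reagents that add atoms: N,N-dimethylformamide, CN(C)C=O; water, O
Why: Vilsmeier–Haack formylation, which on 5-alkylresorcinols goes para to one hydroxyl and ortho to the other (next to the alkyl chain) rather than between the two hydroxyls, the two such positions being equivalent.

**Step 7**
Reactants: 15 2,4-dihydroxy-6-propylbenzaldehyde
Product: 16 4-(benzyloxy)-2-hydroxy-6-propylbenzaldehyde
Conditions: BnBr (1.0 equiv), K2CO3 (1.0 equiv), acetone, reflux
Reagents that add atoms: benzyl bromide, BrCc1ccccc1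
Why: Williamson etherification that is selective for the para hydroxyl, because the ortho hydroxyl is hydrogen-bonded to the aldehyde and far less nucleophilic.

**Step 8**
Reactants: 16 4-(benzyloxy)-2-hydroxy-6-propylbenzaldehyde
Product: 17 4-(benzyloxy)-2-methoxy-6-propylbenzaldehyde
Conditions: MeI (3 equiv), K2CO3 (2 equiv), DMF, rt
Reagents that add atoms: iodomethane, CI
Why: Williamson O-methylation, in which excess MeI in a dipolar aprotic solvent overcomes the chelation of the only remaining phenol.

**Step 9**
Reactants: 17 4-(benzyloxy)-2-methoxy-6-propylbenzaldehyde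
Product: 18 4-(benzyloxy)-2-methoxy-6-propylbenzoic acid
Conditions: NaClO2, NaH2PO4, 2-methylbut-2-ene (excess), t-BuOH/THF/H2O, rt
Reagents that add atoms: sodium chlorite, [Na+].[O-]Cl=O
Why: Pinnick oxidation of the hindered aryl aldehyde to the acid, with the alkene scavenging hypochlorous acid so that the electron-rich ring is not chlorinated and the benzyl ether is untouched.

**Step 10**
Reactants: 18 4-(benzyloxy)-2-methoxy-6-propylbenzoic acid; 12 1-[4-(benzyloxy)-2,3-dihydroxy-6-pentylphenyl]ethan-1-one
Product: 20 3-acetyl-6-(benzyloxy)-2-hydroxy-4-pentylphenyl 4-(benzyloxy)-2-methoxy-6-propylbenzoate, via mixed trifluoroacetic anhydride 19 (not isolated)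
Conditions: (CF3CO)2O (4 equiv), toluene, 0 °C → rt; brief aq. NaHCO3 wash
Reagents that add atoms: none
Why: Trifluoroacetic anhydride mixed-anhydride esterification, the standard depside coupling for fully O-protected 2,6-disubstituted benzoic acids; the electron-rich acyl group is transferred through an acylium-like species to the free 3-OH while the ketone-chelated 2-OH stays inert, and the base-free medium disfavours acyl migration.

**Step 11**
Reactants: 20 3-acetyl-6-(benzyloxy)-2-hydroxy-4-pentylphenyl 4-(benzyloxy)-2-methoxy-6-propylbenzoate
Product: 21 3-acetyl-2,6-dihydroxy-4-pentylphenyl 4-hydroxy-2-methoxy-6-propylbenzoate (CNP0112527.0)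
Conditions: H2 (1 atm), 10% Pd/C, EtOAc, rt
Reagents that add atoms: none
Why: Catalytic hydrogenolysis of both aryl benzyl ethers under neutral conditions, which should leave the hindered aryl ester, the methyl ether and the chelated, electron-rich aryl ketone intact and give no chance for base-induced acyl shift.

**Compound list**
1 | 3,4,5-trimethoxyphenol | COc1cc(O)cc(OC)c1OC | starting material
2 | 2-iodo-3,4,5-trimethoxyphenol | COc1cc(O)c(I)c(OC)c1OC | intermediate
3 | 2-iodo-3,4,5-trimethoxyphenyl trifluoromethanesulfonate | COc1cc(OS(=O)(=O)C(F)(F)F)c(I)c(OC)c1OC | intermediate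
4 | pentylmagnesium bromide | CCCCC[Mg]Br | starting material
5 | N-methoxy-N-methylacetamide | CC(=O)N(C)OC | starting material
6 | [2,3,4-trimethoxy-6-(trifluoromethanesulfonyloxy)phenyl]magnesium bromide (not isolated) | COc1cc(OS(=O)(=O)C(F)(F)F)c([Mg]Br)c(OC)c1OC | intermediate
7 | 3,4,5-trimethoxybenzyne (1,2-didehydro-3,4,5-trimethoxybenzene, not isolated) | COC1=CC#CC(OC)=C1OC | intermediate
8 | (2,3,4-trimethoxy-6-pentylphenyl)magnesium bromide (not isolated) | CCCCCc1cc(OC)c(OC)c(OC)c1[Mg]Br | intermediate
9 | bromomagnesium 1-[methoxy(methyl)amino]-1-(2,3,4-trimethoxy-6-pentylphenyl)ethan-1-olate (racemic, transient, not isolated) | CCCCCc1cc(OC)c(OC)c(OC)c1C(C)(O[Mg]Br)N(C)OC | intermediate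
10 | 1-(2,3,4-trimethoxy-6-pentylphenyl)ethan-1-one | CCCCCc1cc(OC)c(OC)c(OC)c1C(C)=O | intermediate
11 | 1-(2,3,4-trihydroxy-6-pentylphenyl)ethan-1-one | CCCCCc1cc(O)c(O)c(O)c1C(C)=O | intermediate
12 | 1-[4-(benzyloxy)-2,3-dihydroxy-6-pentylphenyl]ethan-1-one | CCCCCc1cc(OCc2ccccc2)c(O)c(O)c1C(C)=O | intermediate
13 | 5-propylbenzene-1,3-diol | CCCc1cc(O)cc(O)c1 | starting material
14 | [(2,4-dihydroxy-6-propylphenyl)methylidene]dimethylazanium chloride (not isolated) | CCCc1cc(O)cc(O)c1C=[N+](C)C.[Cl-] | intermediate
15 | 2,4-dihydroxy-6-propylbenzaldehyde | CCCc1cc(O)cc(O)c1C=O | intermediate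
16 | 4-(benzyloxy)-2-hydroxy-6-propylbenzaldehyde | CCCc1cc(OCc2ccccc2)cc(O)c1C=O | intermediate
17 | 4-(benzyloxy)-2-methoxy-6-propylbenzaldehyde | CCCc1cc(OCc2ccccc2)cc(OC)c1C=O | intermediate
18 | 4-(benzyloxy)-2-methoxy-6-propylbenzoic acid | CCCc1cc(OCc2ccccc2)cc(OC)c1C(=O)O | intermediate
19 | 4-(benzyloxy)-2-methoxy-6-propylbenzoic trifluoroacetic anhydride (not isolated) | CCCc1cc(OCc2ccccc2)cc(OC)c1C(=O)OC(=O)C(F)(F)F | intermediate
20 | 3-acetyl-6-(benzyloxy)-2-hydroxy-4-pentylphenyl 4-(benzyloxy)-2-methoxy-6-propylbenzoate | CCCCCc1cc(OCc2ccccc2)c(OC(=O)c2c(CCC)cc(OCc3ccccc3)cc2OC)c(O)c1C(C)=O | intermediate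
21 | 3-acetyl-2,6-dihydroxy-4-pentylphenyl 4-hydroxy-2-methoxy-6-propylbenzoate | CCCCCc1cc(O)c(OC(=O)c2c(CCC)cc(O)cc2OC)c(O)c1C(C)=O | target

**Step count**
Total step count: 11.
Longest linear sequence: 7 (steps 1, 2, 3, 4, 5, 10, 11).

**Steps most likely to fail**

Step 3. Several things could go wrong:
- The exchange with a primary alkyl Grignard reagent may be sluggish.
- The reagent may attack the sulfonyl sulfur instead.
- The aryne may be consumed by arylmagnesium species.
- The hindered arylmagnesium may enolise the amide and simply be protonated.

The fallback gives up the aryne. Phenol 1 is triflated (Tf2O, pyridine, CH2Cl2) to 3,4,5-trimethoxyphenyl trifluoromethanesulfonate F1. This is joined to 4 in a Kumada coupling (PdCl2(dppf), Et2O/THF, rt) to give 1,2,3-trimethoxy-5-pentylbenzene F2. The two free ring positions of F2 are equivalent, so a Friedel–Crafts acetylation (AcCl, SnCl4, CH2Cl2, 0 °C) can lead only to 10, where the route is rejoined.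

Step 5. Site selectivity may erode through further alkylation at O3, and the pyrogallol-type phenoxide may be oxidised by air. The fallback sets out from 11 and replaces phenoxide alkylation by a Mitsunobu etherification (BnOH 1.0 equiv, PPh3, DIAD, THF, 0 °C). This runs without base and picks the most acidic phenol, O4. It returns directly to 12 and makes no compound outside the list (F0).

Step 10. Acyl transfer between a 2,6-disubstituted acyl donor and a phenol flanked on both sides may be slow, and trifluoroacetylation or acylation at O2 may compete. The fallback sets out from 18, which is converted with (COCl)2 and catalytic DMF in CH2Cl2 into isolated 4-(benzyloxy)-2-methoxy-6-propylbenzoyl chloride F3. This is combined with 12 under Et3N/DMAP in CH2Cl2 under argon. The pathway is nucleophilic catalysis through an acylpyridinium ion, under which any O2 ester can shift to the O3 position, favoured because it keeps the 2-OH/ketone hydrogen bond. The route is rejoined at 20.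

**Further compounds**
F1 | step 3 | 3,4,5-trimethoxyphenyl trifluoromethanesulfonate | COc1cc(OS(=O)(=O)C(F)(F)F)cc(OC)c1OC
F2 | step 3 | 1,2,3-trimethoxy-5-pentylbenzene | CCCCCc1cc(OC)c(OC)c(OC)c1
F0 | step 5 | none | none
F3 | step 10 | 4-(benzyloxy)-2-methoxy-6-propylbenzoyl chloride | CCCc1cc(OCc2ccccc2)cc(OC)c1C(=O)Cl
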